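(Readings and results are calculated from invented constants, and the scatter is random.)

I am given no rate constants, so I want one constant that the runs themselves can supply.

| flask | starting material | temperature | remark | time |
|---|---|---|---|---|
| winter | 1.3 mM | 75 °C | run made earlier |  |
| noon | 6 mM | 90 °C | run made earlier |  |
| alpha | 4.0 mM | 90 °C |  | 5.0 min |
| delta | 3.0 mM | 90 °C |  | 5.0 min |
| gamma | 1.0 mM | 90 °C |  | 5.0 min |
| epsilon | 2.0 mM | 90 °C |  | 5.0 min |
| beta | 1.5 mM | 90 °C |  | 5.0 min |

- winter (time / min: ring / %): 0.667: 19.3; 2.00: 20.3; 3.00: 20.4; 5.00: 20.5
- noon (time / min: ring / %): 0.667: 14.8; 1.33: 14.3; 2.00: 14.8; 2.50: 14.5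

(each reading ± 0.3 percentage points)

- the flasks by amount of ring, in percent of the starting material charged, highest first, at 5.0 min (alpha / delta / gamma / epsilon / beta)
- the amount of ring, in percent of the starting material charged of the flask you put first, at 5.0 min
- the amount of ring, in percent of the starting material charged of the flask you put last, at 5.0 min

- the numbers in the tables scatter with a standard deviation of 0.3 percentage points
- a reading or a percentage of ring counts all its forms, free or not

Suppose starting material closes to ring in a first-order step and pairs with a second molecule of itself in a second-order step. At any moment closing then takes a share E/(E+[starting material]) of what is being used, with E a constant concentration. That share grows as [starting material] falls, so the yield of a run is its average over the fall, (E/c)·ln(1+c/E), where c is the charge.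

The noon readings are flat from 0.667 min on, with a mean of 14.6%, and the winter readings flatten as well, so I take each flask at 5.0 min to stand on its plateau. Winter ran at 75 °C, so I leave it aside. Trying values until the average matches noon gives E = 0.282 mM, the split concentration: the [starting material] at which, in this picture, closing and pairing use it equally fast, an effective molarity as read here from the noon readings.

Now the bracket. In this picture the ring concentration rises with the charge, so a smaller flask holds less than noon's 0.876 mM, which caps gamma at 87.6% and alpha at 21.9%. From below, in the same picture, gamma stays above its opening share, 22.0%, and alpha, being more dilute than noon, stays above 14.6%. The average itself gives 42.7% for gamma and 19.2% for alpha, and it falls as the charge rises, so I rank the flasks by charge, most dilute first.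

The forecast, holding that “Higher dilution gives more ring”, gives gamma > beta > epsilon > delta > alpha, with 40% (23% to 80%) for gamma and 19% (15.5% to 23%) for alpha. Both central values lie inside my bracket, and the forecast's value for gamma is lower than my average by 2.7 percentage points.

The simulation gives gamma > beta > epsilon > delta > alpha, the forecast's order.

    starting material → ring (k = 0.140 s⁻¹, Ea = 102 kJ mol⁻¹)
    2 starting material → open dimer (k = 150 M⁻¹ s⁻¹, Ea = 47.0 kJ mol⁻¹)
    starting material + ring ⇌ idle adduct, settled at all times (K = 2700 M⁻¹, ΔH = −13.0 kJ mol⁻¹)
    starting material + ring → side product (k = 170 M⁻¹ s⁻¹, Ea = 40.0 kJ mol⁻¹)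
    (constants at 90 °C)

Gamma holds 41.0% of ring against my 42.7%, and alpha 18.7% against my 19.2%. Gamma still holds 41.0% at 50.0 min, so the plateau step stood. On beta, at 1.5 mM, the split concentration gives 34.7%, and the flask holds 33.4%.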